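**Strategy.** The chain is cut between its benzylic CH2 (C3) and the ipso carbon of the 4-hydroxyphenyl ring (ring B). The adjacent pair C2–OH/C3H2 is the retron of a terminal oxirane opened at CH2, and the C1 ketone on the resorcinol ring (ring A) can be held as a Weinreb hemiaminal alkoxide. In one flask, lithiated ring A adds to (S)-glycidic Weinreb amide; the chelated adduct, carrying ring A, masked C1 and the intact (S)-oxirane, is then opened at C3 by a ring-B arylcopper reagent. Work-up unveils the α-hydroxy ketone with C2 untouched; mild acid removes the acetal protecting groups.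

Key step: step 4

Assumption: Grignard reagent 8 is taken as its commercial THF solution, racemic at the acetal carbon; 11 and 12 (and F1, F2 of the fallback) are therefore epimer mixtures at that remote carbon, which is lost in step 5.

**Step 1**
Reactants: 1 2-methylresorcinol
Product: 2 1,3-bis(methoxymethoxy)-2-methylbenzene
Conditions: MOMCl, i-Pr2NEt, CH2Cl2, 0 °C → rt
Reagents that add atoms: chloromethyl methyl ether (MOMCl), COCCl
Why: Williamson-type O-alkylation (MOM protection) of both phenols by the reactive α-chloro ether with the amine as HCl scavenger should give the bis-acetal whose oxygens later direct both lithiations; no stereocentre is formed.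

**Step 2**
Reactants: 2 1,3-bis(methoxymethoxy)-2-methylbenzene; 3 prenyl bromide (1-bromo-3-methylbut-2-ene)
Product: 5 1,3-bis(methoxymethoxy)-2-methyl-4-(3-methylbut-2-en-1-yl)benzene, via aryllithium 4 (not isolated)
Conditions: n-BuLi, TMEDA, THF, 0 °C; then CuBr·SMe2 (10 mol %), 3, −78 °C → rt
Reagents that add atoms: none
Why: Directed ortho-metalation followed by copper-catalysed SN2 allylation: OMOM directs n-BuLi to its ortho C–H (the two such positions are equivalent by symmetry) and the arylcopper species should attack prenyl bromide at the primary carbon, giving the linear 3-methylbut-2-enyl group; no stereocentre is formed.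

**Step 3**
Reactants: 6 methyl (2S)-oxirane-2-carboxylate
Product: 7 (2S)-N-methoxy-N-methyloxirane-2-carboxamide
Conditions: MeNH(OMe)·HCl, i-PrMgCl, THF, −20 °C
Reagents that add atoms: N,O-dimethylhydroxylamine hydrochloride, CNOC.Cl
Why: Ester aminolysis by a magnesium amide (Weinreb amide synthesis) should occur at the ester carbonyl faster than any attack on the oxirane at −20 °C, and C2, not being a reacting centre, keeps the (S) configuration of 6.

**Step 4**
Reactants: 5 1,3-bis(methoxymethoxy)-2-methyl-4-(3-methylbut-2-en-1-yl)benzene; 7 (2S)-N-methoxy-N-methyloxirane-2-carboxamide; 8 4-(tetrahydro-2H-pyran-2-yloxy)phenylmagnesium bromide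
Product: 12 (2S)-1-[2,4-bis(methoxymethoxy)-3-methyl-5-(3-methylbut-2-en-1-yl)phenyl]-2-hydroxy-3-[4-(tetrahydro-2H-pyran-2-yloxy)phenyl]propan-1-one, via aryllithium 9 (not isolated), via lithium hemiaminal alkoxide 10 (not isolated), via ring-opened dialkoxide 11 (not isolated)
Conditions: 5, s-BuLi, TMEDA, THF, −78 °C; 7, −78 °C; 8, CuBr·SMe2 (20 mol %), −40 → 0 °C; sat. aq. NH4Cl
Reagents that add atoms: none
Why: s-BuLi/TMEDA deprotonates 5 at the one ring C–H ortho to an OMOM group (directed ortho-metalation) and aryllithium 9 adds to Weinreb amide 7 to give the five-membered Li–O/N–OMe chelate 10, which should not collapse at or below 0 °C, so C1 stays masked and C2 carries no acidic hydrogen. The arylcopper species formed from Grignard reagent 8 and catalytic CuBr·SMe2 then opens the oxirane of 10 by SN2 attack at the unsubstituted CH2 carbon, which forms the bond between that CH2 and the ipso carbon of ring B and joins the two halves; aqueous NH4Cl finally collapses hemiaminal 11 to the aryl ketone. The closest known reaction types are the copper-catalysed opening of terminal epoxides by aryl Grignard reagents and the one-pot Weinreb addition/second organometallic coupling in which the tetrahedral adduct serves as an in-situ ketone protecting group. No ring is closed; the oxirane is opened. No stereocentre is created: C2 is not a reacting centre, so its (S) configuration is that of glycidate 6, and the hemiaminal carbon of 10 and 11 is a transient, uncontrolled centre that vanishes on work-up. The step needs regioselectivity (CH2 versus CH of the oxirane, secured by the fully substituted hemiaminal carbon next to C2), chemoselectivity (oxirane versus carbonyl, secured by the chelated tetrahedral adduct and by copper catalysis at low temperature to outrun bromide opening) and site-selective lithiation (ring C–H versus the benzylic–allylic CH2, secured by OMOM coordination at −78 °C).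

**Step 5**
Reactants: 12 (2S)-1-[2,4-bis(methoxymethoxy)-3-methyl-5-(3-methylbut-2-en-1-yl)phenyl]-2-hydroxy-3-[4-(tetrahydro-2H-pyran-2-yloxy)phenyl]propan-1-one
Product: 13 Lespeflorin C5, (2S)-1-[2,4-dihydroxy-3-methyl-5-(3-methylbut-2-en-1-yl)phenyl]-2-hydroxy-3-(4-hydroxyphenyl)propan-1-one
Conditions: 3 M aq. HCl, MeOH, rt
Reagents that add atoms: none
Why: Acid-catalysed transacetalization to methanol should cleave the two MOM ethers and the THP ether, while dilute acid at room temperature should neither protonate the prenyl double bond nor enolize the α-hydroxy ketone, so the (S) centre is retained.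

**Compound list**

1 | 2-methylresorcinol (2-methylbenzene-1,3-diol) | Cc1c(O)cccc1O | starting material
2 | 1,3-bis(methoxymethoxy)-2-methylbenzene | COCOc1cccc(OCOC)c1C | intermediate
3 | prenyl bromide (1-bromo-3-methylbut-2-ene) | CC(C)=CCBr | starting material
4 | [2,4-bis(methoxymethoxy)-3-methylphenyl]lithium | [Li]c1ccc(OCOC)c(C)c1OCOC | intermediate (not isolated)
5 | 1,3-bis(methoxymethoxy)-2-methyl-4-(3-methylbut-2-en-1-yl)benzene | CC(C)=CCc1ccc(OCOC)c(C)c1OCOC | intermediate
6 | methyl (2S)-oxirane-2-carboxylate (methyl (S)-glycidate) | COC(=O)[C@@H]1CO1 | starting material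
7 | (2S)-N-methoxy-N-methyloxirane-2-carboxamide | CON(C)C(=O)[C@@H]1CO1 | intermediate
8 | 4-(tetrahydro-2H-pyran-2-yloxy)phenylmagnesium bromide (racemic at the acetal carbon, THF solution) | Br[Mg]c1ccc(OC2CCCCO2)cc1 | starting material
9 | [2,4-bis(methoxymethoxy)-3-methyl-5-(3-methylbut-2-en-1-yl)phenyl]lithium | CC(C)=CCc1cc([Li])c(OCOC)c(C)c1OCOC | intermediate (not isolated)
10 | lithium [2,4-bis(methoxymethoxy)-3-methyl-5-(3-methylbut-2-en-1-yl)phenyl][methoxy(methyl)amino][(2S)-oxiran-2-yl]methanolate (both epimers at the hemiaminal carbon) | CC(C)=CCc1cc(C(O[Li])(N(C)OC)[C@@H]2CO2)c(OCOC)c(C)c1OCOC | intermediate (not isolated)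
11 | mixed lithium/bromomagnesium dialkoxide of (2S)-1-[2,4-bis(methoxymethoxy)-3-methyl-5-(3-methylbut-2-en-1-yl)phenyl]-1-[methoxy(methyl)amino]-3-[4-(tetrahydro-2H-pyran-2-yloxy)phenyl]propane-1,2-diol (epimers at the hemiaminal and acetal carbons) | CC(C)=CCc1cc(C(O[Li])(N(C)OC)[C@@H](O[Mg]Br)Cc2ccc(OC3CCCCO3)cc2)c(OCOC)c(C)c1OCOC | intermediate (not isolated)
12 | (2S)-1-[2,4-bis(methoxymethoxy)-3-methyl-5-(3-methylbut-2-en-1-yl)phenyl]-2-hydroxy-3-[4-(tetrahydro-2H-pyran-2-yloxy)phenyl]propan-1-one (two epimers at the acetal carbon) | CC(C)=CCc1cc(C(=O)[C@@H](O)Cc2ccc(OC3CCCCO3)cc2)c(OCOC)c(C)c1OCOC | intermediate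
13 | Lespeflorin C5, (2S)-1-[2,4-dihydroxy-3-methyl-5-(3-methylbut-2-en-1-yl)phenyl]-2-hydroxy-3-(4-hydroxyphenyl)propan-1-one | CC(C)=CCc1cc(C(=O)[C@@H](O)Cc2ccc(O)cc2)c(O)c(C)c1O | target

**Step count.** Total: 5 steps. Longest linear sequence: 4 steps (1, 2, 4, 5); step 3 is a one-step branch.

**Steps most likely to fail**

1. Step 4. The hemiaminal alkoxide 10 may collapse before or during the copper step, so that arylmetal adds to the freed ketone. Bromide may open the oxirane instead of the arylcopper species. The lithiation may take place at the benzylic–allylic CH2 instead of the ring. Fallback, from 6 and 8, back at 12: the order of events is changed so that no masked ketone has to survive the copper step. Grignard reagent 8 with catalytic CuBr·SMe2 at −40 °C should open methyl (S)-glycidate 6 at C3 to give methyl (2S)-2-hydroxy-3-[4-(tetrahydro-2H-pyran-2-yloxy)phenyl]propanoate F1. Aminolysis with MeNH(OMe)·HCl/i-PrMgCl should then give (2S)-2-hydroxy-N-methoxy-N-methyl-3-[4-(tetrahydro-2H-pyran-2-yloxy)phenyl]propanamide F2. F2 is deprotonated at oxygen with one equivalent of i-PrMgCl, treated with aryllithium 9 (made from 5 as in step 4) at −78 °C and quenched with aqueous NH4Cl to give 12.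

2. Step 3. The oxirane may be opened by chloride under the Lewis-acidic magnesium species, or by the amide nitrogen at C3, during the amidation. Fallback, from 6, back at 7: 6 is saponified with one equivalent of KOH in EtOH at 0 °C to potassium (2S)-oxirane-2-carboxylate F3. This salt is coupled with MeNH(OMe)·HCl by EDC·HCl in CH2Cl2 at 0 °C, a carbodiimide amide coupling in which no magnesium halide is present, to give 7.

3. Step 5. The prenyl double bond may be protonated and captured by the neighbouring C4 phenol (chroman ring closure), and acid-catalysed enolization of the α-hydroxy ketone may erode the configuration at C2. Fallback, from 12, back at 13: the acetals are exchanged for silyl ethers under aprotic, buffered conditions. TMSOTf/2,2′-bipyridyl in CH2Cl2 at 0 °C should convert the two aryl MOM ethers and the aryl THP ether into aryl trimethylsilyl ethers and silylate the secondary hydroxyl, giving (2S)-1-[3-methyl-5-(3-methylbut-2-en-1-yl)-2,4-bis(trimethylsilyloxy)phenyl]-2-(trimethylsilyloxy)-3-[4-(trimethylsilyloxy)phenyl]propan-1-one F4. The silyl ethers are then hydrolysed in aqueous THF buffered at pH 5 (AcOH/NaOAc) at rt to give 13.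

**Further compounds**

F1 | step 4 | methyl (2S)-2-hydroxy-3-[4-(tetrahydro-2H-pyran-2-yloxy)phenyl]propanoate | COC(=O)[C@@H](O)Cc1ccc(OC2CCCCO2)cc1
F2 | step 4 | (2S)-2-hydroxy-N-methoxy-N-methyl-3-[4-(tetrahydro-2H-pyran-2-yloxy)phenyl]propanamide | CON(C)C(=O)[C@@H](O)Cc1ccc(OC2CCCCO2)cc1
F3 | step 3 | potassium (2S)-oxirane-2-carboxylate | [K+].[O-]C(=O)[C@@H]1CO1
F4 | step 5 | (2S)-1-[3-methyl-5-(3-methylbut-2-en-1-yl)-2,4-bis(trimethylsilyloxy)phenyl]-2-(trimethylsilyloxy)-3-[4-(trimethylsilyloxy)phenyl]propan-1-one | CC(C)=CCc1cc(C(=O)[C@@H](O[Si](C)(C)C)Cc2ccc(O[Si](C)(C)C)cc2)c(O[Si](C)(C)C)c(C)c1O[Si](C)(C)C
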